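**Plan**

- Unit 1 is the flavone whose ring B carries the bridging ether oxygen at C4'; unit 2 is the flavone that carries this oxygen at C6.
- Retrosynthetic cuts, in order: (a) the 5-O–Me and 4'-O–Bn bonds of unit 2; (b) ring C of unit 2 at O1–C2 and C4–C4a, giving a symmetric 4-aryloxy-3,5-dimethoxyphenol and an aroylacetate; (c) ring A of unit 1 at C5–C6, C7–C8 and C4a–C5, giving a 2-(diazoacetyl)-6-aryl-4-pyranone and methoxyethyne; (d) the pyranone, giving an aryl methyl ketone, ethyl acetate and diethyl oxalate; (e) the diaryl ether at O–C4', giving syringaldehyde and 4-fluoroacetophenone.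
- Enabling feature: ring A of unit 1 has OH at C5 and OMe at C7 (meta), H at C6 and C8, and is fused through C4a/C8a to a 4-pyranone. C5 maps onto a ketene carbon, C6–C7(OMe) onto methoxyethyne, C8 onto the diazo carbon and C8a/C4a onto C2/C3 of the pyranone.
- Forward order: diaryl ether, then the pyranone (ring C of unit 1), then ring A of unit 1 by benzannulation, then ring C of unit 2 by annulation onto the distal phenol (whose ring becomes ring A of unit 2), then deprotection.
- Stereochemistry: the target is achiral, so nothing has to be set.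

Key step: step 9

Remark: methoxyethyne (15) is assumed to be handled as a freshly distilled, cold solution. The only stereocentre on the route, in the transient cyclobutenone 17, is racemic and is erased in the same flask.

**Route**

Step 1
Reactants: 1 syringaldehyde; 2 4-fluoroacetophenone
Product: 3 4-(4-acetylphenoxy)-3,5-dimethoxybenzaldehyde
Conditions: K2CO3, DMSO, 120 °C, N2
Reagents that add atoms: none
Why: Nucleophilic aromatic substitution, in which the para-acetyl group activates the C–F carbon towards the phenoxide of 1, while carbonate in an aprotic solvent is a poor base for a competing Claisen–Schmidt condensation of the methyl ketone with the non-enolisable aldehyde.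

Step 2
Reactants: 3
Product: 5 1-[4-(4-hydroxy-2,6-dimethoxyphenoxy)phenyl]ethan-1-one, via aryl formate 4 (not isolated)
Conditions: mCPBA, CH2Cl2, 0 °C to rt; then K2CO3 (cat.), MeOH, rt
Reagents that add atoms: mCPBA, O=C(OO)c1cccc(Cl)c1
Why: Dakin-type Baeyer–Villiger oxidation, in which the trioxygenated aryl group of the aldehyde migrates far faster than the aryl methyl ketone reacts with a peracid without strong acid, followed by methanolysis of the formate.

Step 3
Reactants: 5
Product: 6 1-{4-[4-(benzyloxy)-2,6-dimethoxyphenoxy]phenyl}ethan-1-one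
Conditions: BnBr, K2CO3, DMF, rt
Reagents that add atoms: benzyl bromide, BrCc1ccccc1
Why: Williamson etherification of the unhindered phenoxide gives a benzyl ether that should survive the enolate, acid, acyl chloride and irradiation steps and is later removed by hydrogenolysis.

Step 4
Reactants: 6
Product: 7 1-{4-[4-(benzyloxy)-2,6-dimethoxyphenoxy]phenyl}butane-1,3-dione
Conditions: NaH, EtOAc, THF, 0 °C to reflux; aq. HCl work-up
Reagents that add atoms: ethyl acetate, CCOC(C)=O
Why: Crossed Claisen condensation of the ketone enolate with ethyl acetate, driven to completion by formation of the stabilised 1,3-diketonate.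

Step 5
Reactants: 7
Product: 9 ethyl 6-{4-[4-(benzyloxy)-2,6-dimethoxyphenoxy]phenyl}-4-oxo-4H-pyran-2-carboxylate, via triketo ester 8 (not isolated)
Conditions: NaOEt, (CO2Et)2, EtOH, rt to 50 °C; then HCl, EtOH, reflux
Reagents that add atoms: diethyl oxalate, CCOC(=O)C(=O)OCC
Why: Claisen condensation of the aroylacetone at its terminal methyl group with diethyl oxalate (the classical entry to 6-arylcomanic esters), followed by acid-catalysed cyclodehydration of the 2,4,6-triketo ester to the 4-pyranone.

Step 6
Reactants: 9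
Product: 10 6-{4-[4-(benzyloxy)-2,6-dimethoxyphenoxy]phenyl}-4-oxo-4H-pyran-2-carboxylic acid
Conditions: LiOH, THF/H2O, 0 °C; then aq. HCl to pH 2
Reagents that add atoms: lithium hydroxide, [Li+].[OH-]
Why: Saponification of the activated 2-carboxylate should outrun conjugate attack on the pyranone at 0 °C, and the acidic work-up would re-close any ring-opened material.

Step 7
Reactants: 10
Product: 12 2-(diazoacetyl)-6-{4-[4-(benzyloxy)-2,6-dimethoxyphenoxy]phenyl}-4H-pyran-4-one, via acid chloride 11 (not isolated)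
Conditions: (COCl)2, DMF (cat.), CH2Cl2, 0 °C to rt; then Me3SiCHN2, THF/MeCN, 0 °C
Reagents that add atoms: trimethylsilyldiazomethane, C[Si](C)(C)C=[N+]=[N-]
Why: Acylation of the diazoalkane by the acyl chloride with loss of the silyl group to chloride (first stage of an Arndt–Eistert sequence in its trimethylsilyldiazomethane variant), as is routine for chromone-2-carbonyl chlorides.

Step 8
Reactants: 13 chloroacetaldehyde dimethyl acetal
Product: 15 methoxyethyne, via sodium methoxyethynide 14 (not isolated)
Conditions: NaNH2, liquid NH3, −33 °C; then saturated aq. NaCl, −70 °C; distillation into cold ClCH2CH2Cl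
Reagents that add atoms: none
Why: Twofold base-induced elimination (HCl, then methanol) gives the sodium alkynide, which is protonated on quenching; this is the standard preparation of 1-alkoxyalkynes from chloroacetals.

Step 9
Reactants: 12; 15 methoxyethyne
Product: 19 2-{4-[4-(benzyloxy)-2,6-dimethoxyphenoxy]phenyl}-5-hydroxy-7-methoxy-4H-chromen-4-one, via pyranonylketene 16 (not isolated), via methoxycyclobutenone 17 (not isolated), via dienylketene 18 (not isolated)
Conditions: hν (300–350 nm, Pyrex), 15 (4 equiv), ClCH2CH2Cl, 5 °C, sealed vessel; then 80 °C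
Reagents that add atoms: none
Why: Proposed new method: light expels N2 from 12 and the 4-oxopyran-2-yl group migrates to the carbene carbon (Wolff rearrangement) to give ketene 16, whose electrophilic central carbon is attacked by the unsubstituted, nucleophilic carbon of 15, so that a (2+2) cycloaddition gives 3-methoxycyclobutenone 17 with the methoxy-bearing carbon bonded to the former diazo carbon. Reversible four-electron electrocyclic opening of 17 gives dienylketene 18, and ring A then closes by a thermal disrotatory six-electron electrocyclisation between the ketene carbon and C3 of the pyranone, after which the C4a–H flanked by two carbonyl groups enolises to the phenol (new bonds C5–C6, C7–C8 and C4a–C5). The closest known reaction type is the Danheiser benzannulation of alkenyl, aryl and heteroaryl α-diazo ketones with alkynyl ethers, which has not been shown with a 4-pyranone as the migrating and ring-closing unit. No stereocentre remains, since the one in 17 is racemic and is destroyed on ring opening. The step needs regioselectivity in the cycloaddition, which the polarisation of the ynol ether secures (OMe ends at C7, meta to the new OH), and site selectivity in the closure, which is secured because the only carbon neighbour of the attachment carbon C2 is C3, the other neighbour being the ring oxygen. The push–pull C2=C3 bond has little aromatic stabilisation to lose and methoxyethyne cannot fragment by a retro-ene path, so closure at 80 °C should be feasible.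

Step 10
Reactants: 19
Product: 20 5-hydroxy-2-[4-(4-hydroxy-2,6-dimethoxyphenoxy)phenyl]-7-methoxy-4H-chromen-4-one
Conditions: H2 (1 atm), Pd/C, THF/EtOAc, rt
Reagents that add atoms: none
Why: Hydrogenolysis of the benzyl aryl ether over palladium on carbon, under which the flavone C2=C3 bond, the diaryl ether and the methyl ethers should be inert.

Step 11
Reactants: 20; 21 ethyl 3-[4-(benzyloxy)phenyl]-3-oxopropanoate
Product: 24 2-[4-(benzyloxy)phenyl]-6-[4-(5-hydroxy-7-methoxy-4-oxo-4H-chromen-2-yl)phenoxy]-5,7-dimethoxy-4H-chromen-4-one, via aroylketene 22 (not isolated), via aryl diketone 23 (not isolated)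
Conditions: 21 (3 equiv), Ph2O, 240 °C, N2 sweep
Reagents that add atoms: none
Why: Mentzer pyrone synthesis, in which thermal loss of ethanol from 21 gives an aroylketene that C-acylates the position ortho to the free hydroxyl (both ortho positions are equivalent and each is activated by OH, an ortho OMe and a para OMe) and the o-hydroxyaryl 1,3-diketone cyclodehydrates to the flavone, while the chelated 5-OH and carbonyl-deactivated ring A of unit 1 should not compete.

Step 12
Reactants: 24
Product: 25 5-hydroxy-6-[4-(5-hydroxy-7-methoxy-4-oxo-4H-chromen-2-yl)phenoxy]-2-(4-hydroxyphenyl)-7-methoxy-4H-chromen-4-one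
Conditions: BCl3, C6HMe5, CH2Cl2, −78 °C to 0 °C; then MeOH/H2O
Reagents that add atoms: none
Why: Chelation-controlled Lewis-acid ether cleavage, in which BCl3 removes the benzyl group (pentamethylbenzene traps the benzyl cation) and, through coordination to the C4 carbonyl of unit 2, only the peri 5-OMe group, leaving both 7-OMe groups and the diaryl ether untouched.

**Compound list**

1 | syringaldehyde (4-hydroxy-3,5-dimethoxybenzaldehyde) | COc1cc(C=O)cc(OC)c1O | starting material
2 | 4-fluoroacetophenone | CC(=O)c1ccc(F)cc1 | starting material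
3 | 4-(4-acetylphenoxy)-3,5-dimethoxybenzaldehyde | COc1cc(C=O)cc(OC)c1Oc1ccc(cc1)C(C)=O | intermediate
4 | 4-(4-acetylphenoxy)-3,5-dimethoxyphenyl formate | COc1cc(OC=O)cc(OC)c1Oc1ccc(cc1)C(C)=O | intermediate
5 | 1-[4-(4-hydroxy-2,6-dimethoxyphenoxy)phenyl]ethan-1-one | COc1cc(O)cc(OC)c1Oc1ccc(cc1)C(C)=O | intermediate
6 | 1-{4-[4-(benzyloxy)-2,6-dimethoxyphenoxy]phenyl}ethan-1-one | COc1cc(OCc2ccccc2)cc(OC)c1Oc1ccc(cc1)C(C)=O | intermediate
7 | 1-{4-[4-(benzyloxy)-2,6-dimethoxyphenoxy]phenyl}butane-1,3-dione | COc1cc(OCc2ccccc2)cc(OC)c1Oc1ccc(cc1)C(=O)CC(C)=O | intermediate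
8 | ethyl 6-{4-[4-(benzyloxy)-2,6-dimethoxyphenoxy]phenyl}-2,4,6-trioxohexanoate | CCOC(=O)C(=O)CC(=O)CC(=O)c1ccc(Oc2c(OC)cc(OCc3ccccc3)cc2OC)cc1 | intermediate
9 | ethyl 6-{4-[4-(benzyloxy)-2,6-dimethoxyphenoxy]phenyl}-4-oxo-4H-pyran-2-carboxylate | CCOC(=O)c1cc(=O)cc(-c2ccc(Oc3c(OC)cc(OCc4ccccc4)cc3OC)cc2)o1 | intermediate
10 | 6-{4-[4-(benzyloxy)-2,6-dimethoxyphenoxy]phenyl}-4-oxo-4H-pyran-2-carboxylic acid | OC(=O)c1cc(=O)cc(-c2ccc(Oc3c(OC)cc(OCc4ccccc4)cc3OC)cc2)o1 | intermediate
11 | 6-{4-[4-(benzyloxy)-2,6-dimethoxyphenoxy]phenyl}-4-oxo-4H-pyran-2-carbonyl chloride | ClC(=O)c1cc(=O)cc(-c2ccc(Oc3c(OC)cc(OCc4ccccc4)cc3OC)cc2)o1 | intermediate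
12 | 2-(diazoacetyl)-6-{4-[4-(benzyloxy)-2,6-dimethoxyphenoxy]phenyl}-4H-pyran-4-one | [N-]=[N+]=CC(=O)c1cc(=O)cc(-c2ccc(Oc3c(OC)cc(OCc4ccccc4)cc3OC)cc2)o1 | intermediate
13 | chloroacetaldehyde dimethyl acetal (2-chloro-1,1-dimethoxyethane) | COC(CCl)OC | starting material
14 | sodium methoxyethynide | [Na+].[C-]#COC | intermediate
15 | methoxyethyne | COC#C | intermediate
16 | (6-{4-[4-(benzyloxy)-2,6-dimethoxyphenoxy]phenyl}-4-oxo-4H-pyran-2-yl)ketene | O=C=Cc1cc(=O)cc(-c2ccc(Oc3c(OC)cc(OCc4ccccc4)cc3OC)cc2)o1 | intermediate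
17 | 4-(6-{4-[4-(benzyloxy)-2,6-dimethoxyphenoxy]phenyl}-4-oxo-4H-pyran-2-yl)-3-methoxycyclobut-2-en-1-one (racemic) | COC1=CC(=O)C1c1cc(=O)cc(-c2ccc(Oc3c(OC)cc(OCc4ccccc4)cc3OC)cc2)o1 | intermediate
18 | 4-(6-{4-[4-(benzyloxy)-2,6-dimethoxyphenoxy]phenyl}-4-oxo-4H-pyran-2-yl)-3-methoxybuta-1,3-dien-1-one (ketene arm cis to the pyranone across C3=C4) | O=C=C/C(OC)=C\c1cc(=O)cc(-c2ccc(Oc3c(OC)cc(OCc4ccccc4)cc3OC)cc2)o1 | intermediate
19 | 2-{4-[4-(benzyloxy)-2,6-dimethoxyphenoxy]phenyl}-5-hydroxy-7-methoxy-4H-chromen-4-one | COc1cc(O)c2c(=O)cc(-c3ccc(Oc4c(OC)cc(OCc5ccccc5)cc4OC)cc3)oc2c1 | intermediate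
20 | 5-hydroxy-2-[4-(4-hydroxy-2,6-dimethoxyphenoxy)phenyl]-7-methoxy-4H-chromen-4-one | COc1cc(O)c2c(=O)cc(-c3ccc(Oc4c(OC)cc(O)cc4OC)cc3)oc2c1 | intermediate
21 | ethyl 3-[4-(benzyloxy)phenyl]-3-oxopropanoate | CCOC(=O)CC(=O)c1ccc(OCc2ccccc2)cc1 | starting material
22 | [4-(benzyloxy)benzoyl]ketene | O=C=CC(=O)c1ccc(OCc2ccccc2)cc1 | intermediate
23 | 1-[4-(benzyloxy)phenyl]-3-{2-hydroxy-5-[4-(5-hydroxy-7-methoxy-4-oxo-4H-chromen-2-yl)phenoxy]-4,6-dimethoxyphenyl}propane-1,3-dione | COc1cc(O)c2c(=O)cc(-c3ccc(Oc4c(OC)cc(O)c(C(=O)CC(=O)c5ccc(OCc6ccccc6)cc5)c4OC)cc3)oc2c1 | intermediate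
24 | 2-[4-(benzyloxy)phenyl]-6-[4-(5-hydroxy-7-methoxy-4-oxo-4H-chromen-2-yl)phenoxy]-5,7-dimethoxy-4H-chromen-4-one | COc1cc(O)c2c(=O)cc(-c3ccc(Oc4c(OC)cc5oc(-c6ccc(OCc7ccccc7)cc6)cc(=O)c5c4OC)cc3)oc2c1 | intermediate
25 | 5-hydroxy-6-[4-(5-hydroxy-7-methoxy-4-oxo-4H-chromen-2-yl)phenoxy]-2-(4-hydroxyphenyl)-7-methoxy-4H-chromen-4-one | COc1cc(O)c2c(=O)cc(-c3ccc(Oc4c(OC)cc5oc(-c6ccc(O)cc6)cc(=O)c5c4O)cc3)oc2c1 | target

**Step count**

Total steps: 12. Longest linear sequence: 11 steps (steps 1 to 7 and 9 to 12, from syringaldehyde); step 8 is a one-step side branch.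

**Steps most likely to fail**

Step 9. The aryl pyranone chromophore may absorb the light and undergo its own photochemistry or sensitise triplet carbene reactions in place of the Wolff migration. The monosubstituted ketene may dimerise before it is trapped, the ynol ether may polymerise, and the product phenol may be acylated by remaining ketene. The fallback takes ring A of unit 1 from a preformed phloroacetophenone and uses only known flavone chemistry. It sets out from ketone 6, which haloform cleavage (NaOCl, NaOH, dioxane/H2O, 50 °C) should convert into 4-[4-(benzyloxy)-2,6-dimethoxyphenoxy]benzoic acid F1. Treatment with (COCl)2 and catalytic DMF should give 4-[4-(benzyloxy)-2,6-dimethoxyphenoxy]benzoyl chloride F2. This is added to commercial 1-(2,6-dihydroxy-4-methoxyphenyl)ethan-1-one deprotonated with excess LiN(SiMe3)2 (THF, −78 °C to rt). This one-flask Baker–Venkataraman-type aroyl transfer should give 1-{4-[4-(benzyloxy)-2,6-dimethoxyphenoxy]phenyl}-3-(2,6-dihydroxy-4-methoxyphenyl)propane-1,3-dione F3. Cyclodehydration (AcOH, catalytic H2SO4, 95 °C) onto either of the two equivalent hydroxyls comes back to the route at 19. Any benzyl ether lost in the acid would be harmless because step 10 removes it anyway.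

Step 11. Reversible O-acylation may dominate over C-acylation, a Pechmann-type closure to a 4-arylcoumarin may compete, and the advanced phenol may degrade at 240 °C. The fallback builds ring C of unit 2 stepwise, setting out from phenol 20. Friedel–Crafts acetylation (AcOH, BF3·OEt2, 80 °C) should give 2-[4-(3-acetyl-4-hydroxy-2,6-dimethoxyphenoxy)phenyl]-5-hydroxy-7-methoxy-4H-chromen-4-one F4. During this step the 5-OH and C4 carbonyl of unit 1 are tied up as a difluoroboron chelate that deactivates its ring A and is hydrolysed on work-up. Claisen–Schmidt condensation with 4-(benzyloxy)benzaldehyde (KOH, EtOH, rt) should give (E)-3-[4-(benzyloxy)phenyl]-1-{2-hydroxy-5-[4-(5-hydroxy-7-methoxy-4-oxo-4H-chromen-2-yl)phenoxy]-4,6-dimethoxyphenyl}prop-2-en-1-one F5. Oxidative cyclisation (catalytic I2, DMSO, 120 °C) comes back to the route at 24.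

Step 1. Substitution by the hindered, formyl-deactivated phenoxide may be slow, and at the temperature it needs a base-mediated aldol condensation between the aldehyde and the methyl ketone may take over. The fallback forms the same C–O bond oxidatively at room temperature, where no enolate chemistry is expected. It sets out from 1, which is coupled with (4-acetylphenyl)boronic acid under Chan–Lam–Evans conditions (Cu(OAc)2, pyridine, 4 Å molecular sieves, CH2Cl2, air, rt), a method known to tolerate phenols with two ortho substituents. It comes back to the route at 3 and makes no new compound (entry F0).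

**Further compounds**

F1 | step 9 | 4-[4-(benzyloxy)-2,6-dimethoxyphenoxy]benzoic acid | OC(=O)c1ccc(Oc2c(OC)cc(OCc3ccccc3)cc2OC)cc1
F2 | step 9 | 4-[4-(benzyloxy)-2,6-dimethoxyphenoxy]benzoyl chloride | ClC(=O)c1ccc(Oc2c(OC)cc(OCc3ccccc3)cc2OC)cc1
F3 | step 9 | 1-{4-[4-(benzyloxy)-2,6-dimethoxyphenoxy]phenyl}-3-(2,6-dihydroxy-4-methoxyphenyl)propane-1,3-dione | COc1cc(O)c(C(=O)CC(=O)c2ccc(Oc3c(OC)cc(OCc4ccccc4)cc3OC)cc2)c(O)c1
F4 | step 11 | 2-[4-(3-acetyl-4-hydroxy-2,6-dimethoxyphenoxy)phenyl]-5-hydroxy-7-methoxy-4H-chromen-4-one | COc1cc(O)c2c(=O)cc(-c3ccc(Oc4c(OC)cc(O)c(C(C)=O)c4OC)cc3)oc2c1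
F5 | step 11 | (E)-3-[4-(benzyloxy)phenyl]-1-{2-hydroxy-5-[4-(5-hydroxy-7-methoxy-4-oxo-4H-chromen-2-yl)phenoxy]-4,6-dimethoxyphenyl}prop-2-en-1-one | COc1cc(O)c2c(=O)cc(-c3ccc(Oc4c(OC)cc(O)c(C(=O)/C=C/c5ccc(OCc6ccccc6)cc5)c4OC)cc3)oc2c1
F0 | step 1 | none | none
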